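**Plan**
1. Retrosynthetic cuts, in order: the two silyl ethers; the ring bond C4–C5 of the cyclohexenone (ring numbered C1 = C=O, C2=C3, C4 = CHOH, C5 = CH2, C6 = C(OH)R; side chain C1'–C17'), which opens the only ring to an acyclic enone with a 2,2-disubstituted oxirane; C1–C2 (lactone + alkenyllithium); the oxirane (back to an α-methylene lactone); C1'–C2' (back to a C16 aldehyde and a C4 acrylate).
2. Enabling feature: in the six-membered carbocycle, C4 is the γ-carbon of the C1=O/C2=C3 enone and C5–C6(OH) is a C–C–O unit on the α' carbon. The ring is thus the retron of an extended enolate opening an α'-spiro-oxirane, and C6 has no hydrogen, so C4 is the only enolizable site.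
3. Forward order: the chain is joined first (aldehyde + acrylate → butyrolactone holding C2', C1', C6, C5, C1), the oxirane is placed on the exocyclic methylene, the lactone acylates a C3 alkenyllithium (C2–C4), and the carbocycle arises last by C4–C5 bond formation; desilylation ends the route.
4. Stereochemistry: C2' by catalyst control in the allylation; C6 by substrate control (oxirane oxygen anti to the chain on the lactone); C4 in the ring closure under control of C6 (cis-4,6-diol); the Z-alkene is bought with the aldehyde and never touched.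

Key step: step 6

Remark: 1, 2 and 7 are taken as purchasable; the locants C1–C6 and C1'–C17' used below are those defined in the plan.

Step 1
Reactants: 1 (Z)-hexadec-9-enal; 2 ethyl 2-(bromomethyl)acrylate
Product: 5 (5S)-3-methylidene-5-[(8Z)-pentadec-8-en-1-yl]oxolan-2-one, via silyl ether ester 3 (not isolated), via hydroxy ester 4 (not isolated)
Conditions: CrCl2 (10 mol%), chiral carbazole bis(oxazoline) ligand (enantiomer giving the S carbinol, 11 mol%), Mn powder, TMSCl, i-Pr2NEt, THF, rt; then 1 M HCl, THF, rt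
Reagents that add atoms: none
Why: Catalytic asymmetric Nozaki–Hiyama–Kishi 2-(alkoxycarbonyl)allylation, in which the allylchromium species from 2 adds to the aldehyde inside the chiral ligand sphere and so sets C2' as S by reagent control, and the γ-hydroxy ester lactonizes on acidic work-up while the remote Z-alkene stays inert.

Step 2
Reactants: 5 (5S)-3-methylidene-5-[(8Z)-pentadec-8-en-1-yl]oxolan-2-one
Product: 6 (3R,6S)-6-[(8Z)-pentadec-8-en-1-yl]-1,5-dioxaspiro[2.4]heptan-4-one
Conditions: t-BuOOH (in decane), DBU, CH2Cl2, 0 °C to rt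
Reagents that add atoms: tert-butyl hydroperoxide, CC(C)(C)OO
Why: Nucleophilic (Weitz–Scheffer-type) epoxidation attacks only the electron-poor exocyclic enoate alkene, not the isolated Z-alkene, and the lactone enolate should close the oxirane with oxygen on the face opposite the C5 chain of the lactone (1,3-induction across the five-membered ring), which sets the future C6.

Step 3
Reactants: 7 triisopropyl(prop-2-yn-1-yloxy)silane
Product: 9 triisopropyl{[(2E)-3-iodoprop-2-en-1-yl]oxy}silane, via alkenylzirconocene chloride 8 (not isolated)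
Conditions: Cp2Zr(H)Cl, THF, rt; then I2, 0 °C
Reagents that add atoms: iodine, II
Why: Hydrozirconation–iodination, in which syn addition of Zr–H places zirconium on the terminal carbon and iodinolysis with retention gives the E-alkenyl iodide.

Step 4
Reactants: 9 triisopropyl{[(2E)-3-iodoprop-2-en-1-yl]oxy}silane; 6 (3R,6S)-6-[(8Z)-pentadec-8-en-1-yl]-1,5-dioxaspiro[2.4]heptan-4-one
Product: 11 (2E)-1-{(2R)-2-[(2S,10Z)-2-hydroxyheptadec-10-en-1-yl]oxiran-2-yl}-4-(triisopropylsilyloxy)but-2-en-1-one, via alkenyllithium 10 (not isolated)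
Conditions: t-BuLi (2.0 equiv), Et2O, −78 °C; then 6, THF, −78 °C; AcOH quench at −78 °C
Reagents that add atoms: none
Why: Iodine–lithium exchange followed by acyl substitution of the lactone by the alkenyllithium; the lactone has no α-hydrogen and its lithium hemiketal alkoxide should survive until the cold acidic quench, so mono-addition gives the enone with the oxirane and both stereocentres untouched.

Step 5
Reactants: 11 (2E)-1-{(2R)-2-[(2S,10Z)-2-hydroxyheptadec-10-en-1-yl]oxiran-2-yl}-4-(triisopropylsilyloxy)but-2-en-1-one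
Product: 12 (2E)-1-{(2R)-2-[(2S,10Z)-2-(tert-butyldimethylsilyloxy)heptadec-10-en-1-yl]oxiran-2-yl}-4-(triisopropylsilyloxy)but-2-en-1-one
Conditions: TBSCl, imidazole, DMF, 0 °C to rt
Reagents that add atoms: tert-butyldimethylsilyl chloride, CC(C)(C)[Si](C)(C)Cl
Why: Silyl ether protection of the secondary C2' alcohol, which would otherwise mask the ketone as a hemiketal and consume base in step 6.

Step 6
Reactants: 12 (2E)-1-{(2R)-2-[(2S,10Z)-2-(tert-butyldimethylsilyloxy)heptadec-10-en-1-yl]oxiran-2-yl}-4-(triisopropylsilyloxy)but-2-en-1-one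
Product: 15 (4S,6R)-6-hydroxy-6-[(2S,10Z)-2-(tert-butyldimethylsilyloxy)heptadec-10-en-1-yl]-4-(triisopropylsilyloxy)cyclohex-2-en-1-one, via potassium dienolate 13 (not isolated), via potassium alkoxide 14 (not isolated)
Conditions: t-BuOK (1.1 equiv), THF/t-BuOH (10:1), 0.01 M, −20 to 0 °C; AcOH quench
Reagents that add atoms: none
Why: Proposed new method: t-BuOK removes a γ-hydrogen at C4 (the only acidic site, since C6 bears no hydrogen; the E geometry of C2=C3 is lost here) and the extended enolate O1–C1=C2–C3=C4 attacks through its γ-carbon the unsubstituted oxirane carbon C5 in an SN2 opening driven by epoxide strain, which forms C4–C5, restores the C2=C3 enone and leaves O6 as alkoxide; the closest known reaction types are the intramolecular γ-alkylation and vinylogous aldol cyclization of dienolates and the enolate–epoxide cyclization of epoxy ketones and epoxy nitriles. The carbocycle C1–C6 closes in a 6-endo-tet mode with respect to the oxirane and holds the whole dienolate, whereas attack by C2 or O1 would need a four-membered ring and attack at the quaternary C6 a five-membered one, so only the γ-carbon can reach the electrophile. C6 is not touched and keeps the configuration of the oxirane; C4 is set in the ring closure by the oxirane itself, because the near-collinear C4···C5–O6 alignment puts O6 pseudo-equatorial on the sofa-like transition state and the bulky OTIPS group at the enol ether terminus takes the outward position that becomes pseudo-equatorial, which gives O4 cis to O6 (4S with 6R). The step needs γ- over α- or O-alkylation, which ring size secures, and access to the dienolate isomer with C6 and C3 cis on C1=C2, which reversible proton transfer in t-BuOH should supply while the unreactive isomers are recycled. The α-ketol alkoxide formed is a far weaker base than the dienolate, so the medium loses basicity as the reaction proceeds and epimerization at C4 should stay slow up to the acidic quench.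

Step 7
Reactants: 15 (4S,6R)-6-hydroxy-6-[(2S,10Z)-2-(tert-butyldimethylsilyloxy)heptadec-10-en-1-yl]-4-(triisopropylsilyloxy)cyclohex-2-en-1-one
Product: 16 (4S,6R)-4,6-dihydroxy-6-[(2S,10Z)-2-hydroxyheptadec-10-en-1-yl]cyclohex-2-en-1-one
Conditions: HF·pyridine, pyridine, THF, 0 °C to rt
Reagents that add atoms: none
Why: Global desilylation by buffered fluoride, which should cleave both silyl ethers under nearly neutral conditions and leave the γ-hydroxy enone and the tertiary α-ketol intact.

**Compound list**
1 | (Z)-hexadec-9-enal | CCCCCC/C=C\CCCCCCCC=O | starting material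
2 | ethyl 2-(bromomethyl)acrylate | C=C(CBr)C(=O)OCC | starting material
3 | ethyl (4S,12Z)-2-methylidene-4-(trimethylsilyloxy)nonadec-12-enoate | CCCCCC/C=C\CCCCCCC[C@H](O[Si](C)(C)C)CC(=C)C(=O)OCC | intermediate
4 | ethyl (4S,12Z)-4-hydroxy-2-methylidenenonadec-12-enoate | CCCCCC/C=C\CCCCCCC[C@H](O)CC(=C)C(=O)OCC | intermediate
5 | (5S)-3-methylidene-5-[(8Z)-pentadec-8-en-1-yl]oxolan-2-one | CCCCCC/C=C\CCCCCCC[C@H]1CC(=C)C(=O)O1 | intermediate
6 | (3R,6S)-6-[(8Z)-pentadec-8-en-1-yl]-1,5-dioxaspiro[2.4]heptan-4-one (oxirane oxygen trans to the chain) | CCCCCC/C=C\CCCCCCC[C@H]1C[C@@]2(CO2)C(=O)O1 | intermediate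
7 | triisopropyl(prop-2-yn-1-yloxy)silane | C#CCO[Si](C(C)C)(C(C)C)C(C)C | starting material
8 | chloro[(1E)-3-(triisopropylsilyloxy)prop-1-en-1-yl]zirconocene | Cl[Zr](/C=C/CO[Si](C(C)C)(C(C)C)C(C)C)(C1C=CC=C1)C1C=CC=C1 | intermediate
9 | triisopropyl{[(2E)-3-iodoprop-2-en-1-yl]oxy}silane | I/C=C/CO[Si](C(C)C)(C(C)C)C(C)C | intermediate
10 | [(1E)-3-(triisopropylsilyloxy)prop-1-en-1-yl]lithium | [Li]/C=C/CO[Si](C(C)C)(C(C)C)C(C)C | intermediate
11 | (2E)-1-{(2R)-2-[(2S,10Z)-2-hydroxyheptadec-10-en-1-yl]oxiran-2-yl}-4-(triisopropylsilyloxy)but-2-en-1-one | CCCCCC/C=C\CCCCCCC[C@H](O)C[C@@]1(CO1)C(=O)/C=C/CO[Si](C(C)C)(C(C)C)C(C)C | intermediate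
12 | (2E)-1-{(2R)-2-[(2S,10Z)-2-(tert-butyldimethylsilyloxy)heptadec-10-en-1-yl]oxiran-2-yl}-4-(triisopropylsilyloxy)but-2-en-1-one | CCCCCC/C=C\CCCCCCC[C@H](O[Si](C)(C)C(C)(C)C)C[C@@]1(CO1)C(=O)/C=C/CO[Si](C(C)C)(C(C)C)C(C)C | intermediate
13 | potassium dienolate of 12 (extended enolate O1–C1=C2–C3=C4, geometry not fixed) | CCCCCC/C=C\CCCCCCC[C@H](O[Si](C)(C)C(C)(C)C)C[C@@]1(CO1)C([O-])=CC=CO[Si](C(C)C)(C(C)C)C(C)C.[K+] | intermediate
14 | potassium C6 alkoxide of 15 | CCCCCC/C=C\CCCCCCC[C@H](O[Si](C)(C)C(C)(C)C)C[C@@]1([O-])C[C@H](O[Si](C(C)C)(C(C)C)C(C)C)C=CC1=O.[K+] | intermediate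
15 | (4S,6R)-6-hydroxy-6-[(2S,10Z)-2-(tert-butyldimethylsilyloxy)heptadec-10-en-1-yl]-4-(triisopropylsilyloxy)cyclohex-2-en-1-one | CCCCCC/C=C\CCCCCCC[C@H](O[Si](C)(C)C(C)(C)C)C[C@@]1(O)C[C@H](O[Si](C(C)C)(C(C)C)C(C)C)C=CC1=O | intermediate
16 | (4S,6R)-4,6-dihydroxy-6-[(2S,10Z)-2-hydroxyheptadec-10-en-1-yl]cyclohex-2-en-1-one | CCCCCC/C=C\CCCCCCC[C@H](O)C[C@@]1(O)C[C@H](O)C=CC1=O | target

**Step count and risks**
Total steps: 7. Longest linear sequence: 6 (steps 1, 2, 4, 5, 6, 7 from aldehyde 1; step 3 is a one-step branch).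

Steps most likely to fail:

1. Step 6 (proposed new method). The extended enolate may not reach the geometry needed for ring closure, or may be diverted into a Favorskii-type contraction or an α-ketol shift. Reversible γ-deprotonation of the product may also erode the C4 configuration, and silyl migration from O4 (the reason for the slow-migrating TIPS group) is a further drain. Fallback with known reaction types, from 6 back to 16: a vinylcuprate (CH2=CHMgBr, CuI, THF, −40 °C) should open the oxirane of 6 at its CH2 group to the allyl hydroxy lactone F1, which makes the C4–C5 bond between two molecules. Aminolysis with MeNH(OMe)·HCl and i-PrMgCl gives the dihydroxy Weinreb amide F2, and excess allylmagnesium bromide gives the β,γ-unsaturated ketone F3. Ring-closing metathesis with the first-generation Grubbs catalyst RuCl2(PCy3)2(=CHPh), which should leave the internal Z-alkene alone, closes the ring at C3=C4 to the cyclohex-4-enone F4. Hydroxyl-directed epoxidation (VO(acac)2, t-BuOOH, CH2Cl2) from the face of the C6 hydroxyl gives the cis-epoxy ketone F5, and Et3N opens this β,γ-epoxy ketone by β-elimination to the cis-γ-hydroxy enone, which is 16; no protecting group is needed.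

2. Step 2. Facial selectivity in the oxirane closure may be poor across the flat lactone, and the peroxide anion may attack the lactone carbonyl. Fallback with reagent control, from 5 back to 6: DIBAL-H (CH2Cl2, −78 to 0 °C) reduces the lactone to the allylic diol F6. Sharpless asymmetric epoxidation (Ti(OiPr)4, L-(+)-diethyl tartrate, t-BuOOH, 4 Å sieves, CH2Cl2, −20 °C) sets the oxirane to give the epoxy diol F7. TEMPO with PhI(OAc)2 oxidizes the primary alcohol and the resulting lactol to the lactone 6.

3. Step 4. The alkenyllithium may add a second time once the hemiketal alkoxide collapses, or that alkoxide may open or rearrange the neighbouring oxirane. Fallback, from 6 back to 12: ring-opening of 6 with MeNH(OMe)·HCl and i-PrMgCl (THF, −20 °C) gives the hydroxy Weinreb amide F8, and TBSCl with imidazole gives the silyl ether F9. Alkenyllithium 10 (from 9) then gives ketone 12 directly, the chelated tetrahedral adduct excluding over-addition; steps 4 and 5 are bypassed.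

**Further compounds**
F1 | step 6 | (3S,5S)-3-hydroxy-5-[(8Z)-pentadec-8-en-1-yl]-3-(prop-2-en-1-yl)oxolan-2-one | CCCCCC/C=C\CCCCCCC[C@H]1C[C@@](O)(CC=C)C(=O)O1
F2 | step 6 | (2S,4S,12Z)-2,4-dihydroxy-N-methoxy-N-methyl-2-(prop-2-en-1-yl)nonadec-12-enamide | CCCCCC/C=C\CCCCCCC[C@H](O)C[C@@](O)(CC=C)C(=O)N(C)OC
F3 | step 6 | (5S,7S,15Z)-5,7-dihydroxy-5-(prop-2-en-1-yl)docosa-1,15-dien-4-one | CCCCCC/C=C\CCCCCCC[C@H](O)C[C@@](O)(CC=C)C(=O)CC=C
F4 | step 6 | (2S)-2-hydroxy-2-[(2S,10Z)-2-hydroxyheptadec-10-en-1-yl]cyclohex-4-en-1-one | CCCCCC/C=C\CCCCCCC[C@H](O)C[C@@]1(O)CC=CCC1=O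
F5 | step 6 | (1R,4R,6S)-4-hydroxy-4-[(2S,10Z)-2-hydroxyheptadec-10-en-1-yl]-7-oxabicyclo[4.1.0]heptan-3-one | CCCCCC/C=C\CCCCCCC[C@H](O)C[C@@]1(O)C[C@@H]2O[C@@H]2CC1=O
F6 | step 2 | (4S,12Z)-2-methylidenenonadec-12-ene-1,4-diol | CCCCCC/C=C\CCCCCCC[C@H](O)CC(=C)CO
F7 | step 2 | [(2S)-2-[(2S,10Z)-2-hydroxyheptadec-10-en-1-yl]oxiran-2-yl]methanol | CCCCCC/C=C\CCCCCCC[C@H](O)C[C@@]1(CO1)CO
F8 | step 4 | (2R)-2-[(2S,10Z)-2-hydroxyheptadec-10-en-1-yl]-N-methoxy-N-methyloxirane-2-carboxamide | CCCCCC/C=C\CCCCCCC[C@H](O)C[C@@]1(CO1)C(=O)N(C)OC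
F9 | step 4 | (2R)-2-[(2S,10Z)-2-(tert-butyldimethylsilyloxy)heptadec-10-en-1-yl]-N-methoxy-N-methyloxirane-2-carboxamide | CCCCCC/C=C\CCCCCCC[C@H](O[Si](C)(C)C(C)(C)C)C[C@@]1(CO1)C(=O)N(C)OC
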